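**Retrosynthetic overview**
1. The target is prostaglandin E3 1,15-lactone 11-acetate; the acetate goes on last, after the C11 silyl ether is removed.
2. The 5Z-alkene comes from syn semi-hydrogenation of a 13-membered cycloalkyne, closed by ring-closing alkyne metathesis at C5≡C6. This lactone ring is the only ring made in the route, and it is formed last.
3. The C1–O15 ester bond comes from acylating the free 15-OH with hept-5-ynoic acid.
4. The cyclopentanone core (ring bought as the enone, C11 stereocentre included) comes from a three-component coupling: (R)-4-silyloxycyclopentenone, the ω-chain alkenyl zincate (C12–C13 bond) and 1-iodobut-2-yne (C7–C8 bond).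
5. The ω-chain comes from (Z)-hex-3-enal and a stannylvinyllithium; a Sharpless kinetic resolution sets C15.

Assumption: the target is read as (8R,11R,12R,15S; 5Z,13E,17Z), and compounds 1, 3, 8, 10 and 16 are taken as purchasable.

**Route**

Step 1
Reactants: 1 (3Z)-hex-3-en-1-ol
Product: 2 (3Z)-hex-3-enal
Conditions: Dess–Martin periodinane (1.2 equiv), NaHCO3, CH2Cl2, 0 °C to rt; used crude at once
Reagents that add atoms: none
Why: Buffered Dess–Martin oxidation is fast and near neutral, so the skipped Z-alkene neither isomerises nor moves into conjugation.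

Step 2
Reactants: 3 (E)-1,2-bis(tributylstannyl)ethene; 2 (3Z)-hex-3-enal
Product: 5 rac-(1E,5Z)-1-(tributylstannyl)octa-1,5-dien-3-ol, via (E)-2-(tributylstannyl)vinyllithium 4 (not isolated)
Conditions: 3, n-BuLi (1.0 equiv), THF, −78 °C, 1 h; then 2, −78 °C; H2O quench
Reagents that add atoms: none
Why: Tin–lithium exchange of one stannyl group keeps the E geometry, and 1,2-addition of the alkenyllithium to the aldehyde at −78 °C outruns enolisation, giving the racemic γ-stannyl allylic alcohol.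

Step 3
Reactants: 5 rac-(1E,5Z)-1-(tributylstannyl)octa-1,5-dien-3-ol
Product: 6 (1E,3S,5Z)-1-(tributylstannyl)octa-1,5-dien-3-ol
Conditions: Ti(OiPr)4 (1.0 equiv), D-(−)-diisopropyl tartrate (1.2 equiv), t-BuOOH (0.7 equiv), 4 Å MS, CH2Cl2, −20 °C
Reagents that add atoms: none
Why: In this Sharpless kinetic resolution the D-(−)-tartrate complex epoxidises the (R)-alcohol far faster, so the (S)-alcohol (the C15 configuration) is recovered in high ee at just over 50% conversion, while the homoallylic 5Z-alkene reacts much more slowly.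

Step 4
Reactants: 6 (1E,3S,5Z)-1-(tributylstannyl)octa-1,5-dien-3-ol
Product: 7 triethyl{[(1E,3S,5Z)-1-(tributylstannyl)octa-1,5-dien-3-yl]oxy}silane
Conditions: Et3SiCl, imidazole, CH2Cl2, 0 °C
Reagents that add atoms: chlorotriethylsilane, CC[Si](Cl)(CC)CC
Why: Silyl ether formation masks the alcohol for the organometallic step and leaves the stereocentre untouched.

Step 5
Reactants: 8 1-bromobut-2-yne
Product: 9 1-iodobut-2-yne
Conditions: NaI (1.5 equiv), acetone, rt, dark; used fresh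
Reagents that add atoms: sodium iodide, [Na+].[I-]
Why: Finkelstein halide exchange, driven by precipitation of the sodium halide, gives the more reactive propargylic iodide needed for enolate trapping.

Step 6
Reactants: 7 triethyl{[(1E,3S,5Z)-1-(tributylstannyl)octa-1,5-dien-3-yl]oxy}silane; 10 (4R)-4-[(tert-butyldimethylsilyl)oxy]cyclopent-2-en-1-one; 9 1-iodobut-2-yne
Product: 14 (2R,3R,4R)-2-(but-2-yn-1-yl)-4-[(tert-butyldimethylsilyl)oxy]-3-[(1E,3S,5Z)-3-[(triethylsilyl)oxy]octa-1,5-dien-1-yl]cyclopentan-1-one, via alkenyllithium 11 (not isolated), via lithium alkenyldimethylzincate 12 (not isolated), via zinc enolate 13 (not isolated)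
Conditions: 7, n-BuLi, THF, −78 °C; Me2Zn (1.0 equiv), −78 °C; 10, −78 °C, 1 h; then HMPA, 9 (5 equiv), −78 to −40 °C; aq NH4Cl
Reagents that add atoms: none
Why: In this Noyori-type three-component coupling the alkenyl zincate adds 1,4 to the enone anti to the C11 silyloxy group (sets C12), and the regiodefined enolate is alkylated by the propargylic iodide anti to the new side chain (sets C8), giving the all-trans cyclopentanone.

Step 7
Reactants: 14 (2R,3R,4R)-2-(but-2-yn-1-yl)-4-[(tert-butyldimethylsilyl)oxy]-3-[(1E,3S,5Z)-3-[(triethylsilyl)oxy]octa-1,5-dien-1-yl]cyclopentan-1-one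
Product: 15 (2R,3R,4R)-2-(but-2-yn-1-yl)-4-[(tert-butyldimethylsilyl)oxy]-3-[(1E,3S,5Z)-3-hydroxyocta-1,5-dien-1-yl]cyclopentan-1-one
Conditions: PPTS (0.2 equiv), MeOH/CH2Cl2 (1:1), 0 °C
Reagents that add atoms: none
Why: Acid-catalysed methanolysis (chemoselective desilylation) cleaves the less hindered triethylsilyl ether much faster than the tert-butyldimethylsilyl ether, and the mild acid does not cause β-elimination at C11.

Step 8
Reactants: 15 (2R,3R,4R)-2-(but-2-yn-1-yl)-4-[(tert-butyldimethylsilyl)oxy]-3-[(1E,3S,5Z)-3-hydroxyocta-1,5-dien-1-yl]cyclopentan-1-one; 16 hept-5-ynoic acid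
Product: 17 (1E,3S,5Z)-1-[(1R,2R,5R)-2-(but-2-yn-1-yl)-5-[(tert-butyldimethylsilyl)oxy]-3-oxocyclopentyl]octa-1,5-dien-3-yl hept-5-ynoate
Conditions: DCC (1.3 equiv), DMAP (0.1 equiv), CH2Cl2, 0 °C to rt
Reagents that add atoms: none
Why: Steglich esterification acylates the only free hydroxyl with retention at C15, and catalytic DMAP in the cold avoids β-elimination of the silyloxy ketone.

Step 9
Reactants: 17 (1E,3S,5Z)-1-[(1R,2R,5R)-2-(but-2-yn-1-yl)-5-[(tert-butyldimethylsilyl)oxy]-3-oxocyclopentyl]octa-1,5-dien-3-yl hept-5-ynoate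
Product: 18 5,6-didehydro-prostaglandin E3 1,15-lactone 11-(tert-butyldimethylsilyl) ether (13-membered cycloalkyne lactone; C5≡C6; 8R,11R,12R,15S; 13E,17Z)
Conditions: Mo(≡CC6H4-4-OMe)(OSiPh3)3 (5 mol%), 5 Å MS, toluene (2 mM), rt to 60 °C
Reagents that add atoms: none
Why: Ring-closing alkyne metathesis of the two methyl-capped alkynes is driven by loss of volatile but-2-yne, and the molybdenum alkylidyne leaves the C13 and C17 alkenes, the ketone and the silyl ether untouched.

Step 10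
Reactants: 18 5,6-didehydro-prostaglandin E3 1,15-lactone 11-(tert-butyldimethylsilyl) ether
Product: 19 prostaglandin E3 1,15-lactone 11-(tert-butyldimethylsilyl) ether (5Z,13E,17Z; 8R,11R,12R,15S)
Conditions: H2 (1 atm), Pd/CaCO3 poisoned with Pb(OAc)2, quinoline, hexane/EtOAc, rt; stopped at 1 equiv H2
Reagents that add atoms: none
Why: Lindlar-type syn semi-hydrogenation turns the ring alkyne into the 5Z-alkene, and the poisoned palladium reduces the disubstituted 13E and 17Z alkenes much more slowly.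

Step 11
Reactants: 19 prostaglandin E3 1,15-lactone 11-(tert-butyldimethylsilyl) ether
Product: 20 prostaglandin E3 1,15-lactone, (5Z,8R,11R,12R,13E,15S,17Z)-11-hydroxy-9-oxoprosta-5,13,17-trien-1,15-olide
Conditions: aq HF (48%), MeCN, 0 °C
Reagents that add atoms: none
Why: Fluoride desilylation under acidic, non-basic conditions frees the C11 hydroxyl without β-elimination or lactone opening.

Step 12
Reactants: 20 prostaglandin E3 1,15-lactone
Product: 21 prostaglandin E3 1,15-lactone 11-acetate, (5Z,8R,11R,12R,13E,15S,17Z)-11-acetoxy-9-oxoprosta-5,13,17-trien-1,15-olide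
Conditions: Ac2O, pyridine, CH2Cl2, 0 °C to rt, no DMAP
Reagents that add atoms: acetic anhydride, CC(=O)OC(C)=O
Why: O-Acylation of the single secondary hydroxyl proceeds with retention at C11, and DMAP-free, cold, short conditions keep the β-acetoxy ketone from eliminating to the enone.

**Compound list**

1 | (3Z)-hex-3-en-1-ol | CC/C=C\CCO | starting material
2 | (3Z)-hex-3-enal | CC/C=C\CC=O | intermediate
3 | (E)-1,2-bis(tributylstannyl)ethene | CCCC[Sn](CCCC)(CCCC)/C=C/[Sn](CCCC)(CCCC)CCCC | starting material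
4 | (E)-2-(tributylstannyl)vinyllithium (not isolated) | [Li]/C=C/[Sn](CCCC)(CCCC)CCCC | intermediate
5 | rac-(1E,5Z)-1-(tributylstannyl)octa-1,5-dien-3-ol | CC/C=C\CC(O)/C=C/[Sn](CCCC)(CCCC)CCCC | intermediate
6 | (1E,3S,5Z)-1-(tributylstannyl)octa-1,5-dien-3-ol | CC/C=C\C[C@H](O)/C=C/[Sn](CCCC)(CCCC)CCCC | intermediate
7 | triethyl{[(1E,3S,5Z)-1-(tributylstannyl)octa-1,5-dien-3-yl]oxy}silane | CC/C=C\C[C@H](O[Si](CC)(CC)CC)/C=C/[Sn](CCCC)(CCCC)CCCC | intermediate
8 | 1-bromobut-2-yne | CC#CCBr | starting material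
9 | 1-iodobut-2-yne | CC#CCI | intermediate
10 | (4R)-4-[(tert-butyldimethylsilyl)oxy]cyclopent-2-en-1-one | CC(C)(C)[Si](C)(C)O[C@@H]1CC(=O)C=C1 | starting material
11 | [(1E,3S,5Z)-3-[(triethylsilyl)oxy]octa-1,5-dien-1-yl]lithium (not isolated) | CC/C=C\C[C@H](O[Si](CC)(CC)CC)/C=C/[Li] | intermediate
12 | lithium dimethyl[(1E,3S,5Z)-3-[(triethylsilyl)oxy]octa-1,5-dien-1-yl]zincate (not isolated) | [Li+].CC/C=C\C[C@H](O[Si](CC)(CC)CC)/C=C/[Zn-](C)C | intermediate
13 | lithium dimethylzincate enolate (C8=C9–O) of (4R)-trans-4-[(tert-butyldimethylsilyl)oxy]-3-[(1E,3S,5Z)-3-[(triethylsilyl)oxy]octa-1,5-dien-1-yl]cyclopentanone (not isolated) | [Li+].CC/C=C\C[C@H](O[Si](CC)(CC)CC)/C=C/[C@H]1[C@H](O[Si](C)(C)C(C)(C)C)CC(O[Zn-](C)C)=C1 | intermediate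
14 | (2R,3R,4R)-2-(but-2-yn-1-yl)-4-[(tert-butyldimethylsilyl)oxy]-3-[(1E,3S,5Z)-3-[(triethylsilyl)oxy]octa-1,5-dien-1-yl]cyclopentan-1-one | CC/C=C\C[C@H](O[Si](CC)(CC)CC)/C=C/[C@H]1[C@H](O[Si](C)(C)C(C)(C)C)CC(=O)[C@@H]1CC#CC | intermediate
15 | (2R,3R,4R)-2-(but-2-yn-1-yl)-4-[(tert-butyldimethylsilyl)oxy]-3-[(1E,3S,5Z)-3-hydroxyocta-1,5-dien-1-yl]cyclopentan-1-one | CC/C=C\C[C@H](O)/C=C/[C@H]1[C@H](O[Si](C)(C)C(C)(C)C)CC(=O)[C@@H]1CC#CC | intermediate
16 | hept-5-ynoic acid | CC#CCCCC(=O)O | starting material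
17 | (1E,3S,5Z)-1-[(1R,2R,5R)-2-(but-2-yn-1-yl)-5-[(tert-butyldimethylsilyl)oxy]-3-oxocyclopentyl]octa-1,5-dien-3-yl hept-5-ynoate | CC/C=C\C[C@H](OC(=O)CCCC#CC)/C=C/[C@H]1[C@H](O[Si](C)(C)C(C)(C)C)CC(=O)[C@@H]1CC#CC | intermediate
18 | 5,6-didehydro-prostaglandin E3 1,15-lactone 11-(tert-butyldimethylsilyl) ether | CC/C=C\C[C@H]1/C=C/[C@H]2[C@H](O[Si](C)(C)C(C)(C)C)CC(=O)[C@@H]2CC#CCCCC(=O)O1 | intermediate
19 | prostaglandin E3 1,15-lactone 11-(tert-butyldimethylsilyl) ether | CC/C=C\C[C@H]1/C=C/[C@H]2[C@H](O[Si](C)(C)C(C)(C)C)CC(=O)[C@@H]2C/C=C\CCCC(=O)O1 | intermediate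
20 | prostaglandin E3 1,15-lactone | CC/C=C\C[C@H]1/C=C/[C@H]2[C@H](O)CC(=O)[C@@H]2C/C=C\CCCC(=O)O1 | intermediate
21 | prostaglandin E3 1,15-lactone 11-acetate | CC/C=C\C[C@H]1/C=C/[C@H]2[C@H](OC(C)=O)CC(=O)[C@@H]2C/C=C\CCCC(=O)O1 | target

**Step count**

Total: 12 steps. Longest linear sequence: 11 steps (steps 1, 2, 3, 4, 6, 7, 8, 9, 10, 11, 12); step 5 is a one-step side branch.

**Steps most likely to fail, with fallbacks**

Step 6 (three-component coupling). The alkylation of the enolate is the weak point, since proton transfer and β-elimination of the silyloxy group compete. The fallback sets out from 7 and comes back at 14. Enolate 13 is made from 7 and 10 as before but is trapped at −78 °C by the much faster aldol reaction with but-2-ynal F2, freshly released from commercial but-2-ynal diethyl acetal with aqueous formic acid. This gives (2S,3R,4R)-4-[(tert-butyldimethylsilyl)oxy]-2-(1-hydroxybut-2-yn-1-yl)-3-[(1E,3S,5Z)-3-[(triethylsilyl)oxy]octa-1,5-dien-1-yl]cyclopentan-1-one F3 as a mixture of carbinol epimers. PhOC(S)Cl and pyridine turn it into O-{1-[(1S,2R,3R)-3-[(tert-butyldimethylsilyl)oxy]-5-oxo-2-[(1E,3S,5Z)-3-[(triethylsilyl)oxy]octa-1,5-dien-1-yl]cyclopentyl]but-2-yn-1-yl} O-phenyl carbonothioate F4. Barton–McCombie deoxygenation (Bu3SnH, AIBN, toluene, 80 °C) then removes the propargylic oxygen and gives 14.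

Step 9 (ring-closing alkyne metathesis). Strain in the 13-membered cycloalkyne, which also holds an E-alkene and is fused to the cyclopentane, may favour oligomers. The fallback sets out from 14 and comes back at 19, closing the ring at the ester bond instead. Acid 16 is esterified (MeOH, cat. H2SO4) to methyl hept-5-ynoate F5. Intermolecular alkyne cross-metathesis of 14 with excess F5 (same molybdenum alkylidyne, 5 Å MS, toluene) gives methyl 7-[(1R,2R,3R)-3-[(tert-butyldimethylsilyl)oxy]-5-oxo-2-[(1E,3S,5Z)-3-[(triethylsilyl)oxy]octa-1,5-dien-1-yl]cyclopentyl]hept-5-ynoate F6. Semi-hydrogenation over Pd/CaCO3 poisoned with Pb(OAc)2 gives methyl (5Z)-7-[(1R,2R,3R)-3-[(tert-butyldimethylsilyl)oxy]-5-oxo-2-[(1E,3S,5Z)-3-[(triethylsilyl)oxy]octa-1,5-dien-1-yl]cyclopentyl]hept-5-enoate F7. PPTS in MeOH frees the C15 hydroxyl to give prostaglandin E3 methyl ester 11-(tert-butyldimethylsilyl) ether F8. Porcine liver esterase at pH 7.5 hydrolyses the ester without harming the β-silyloxy ketone and gives prostaglandin E3 11-(tert-butyldimethylsilyl) ether F9. Corey–Nicolaou macrolactonisation (2,2′-dipyridyl disulfide and PPh3, then slow addition to refluxing xylene at high dilution) gives 19.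

Step 2 (alkenyllithium addition to aldehyde 2). The aldehyde is enolisable and prone to slip into conjugation, and the alkenyllithium is strongly basic. The fallback sets out from 2 and comes back at 5. Aldehyde 2 is treated with the less basic HC≡CMgBr in THF at −78 °C to give rac-(5Z)-oct-5-en-1-yn-3-ol F1. Syn hydrostannation of the terminal alkyne with Bu3SnH and catalytic PdCl2(PPh3)2 in THF at 0 °C, followed by chromatographic removal of the minor internal stannane, gives 5.

**Further compounds**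

F1 | step 2 | rac-(5Z)-oct-5-en-1-yn-3-ol | CC/C=C\CC(O)C#C
F2 | step 6 | but-2-ynal | CC#CC=O
F3 | step 6 | (2S,3R,4R)-4-[(tert-butyldimethylsilyl)oxy]-2-(1-hydroxybut-2-yn-1-yl)-3-[(1E,3S,5Z)-3-[(triethylsilyl)oxy]octa-1,5-dien-1-yl]cyclopentan-1-one (carbinol epimers) | CC/C=C\C[C@H](O[Si](CC)(CC)CC)/C=C/[C@H]1[C@H](O[Si](C)(C)C(C)(C)C)CC(=O)[C@@H]1C(O)C#CC
F4 | step 6 | O-{1-[(1S,2R,3R)-3-[(tert-butyldimethylsilyl)oxy]-5-oxo-2-[(1E,3S,5Z)-3-[(triethylsilyl)oxy]octa-1,5-dien-1-yl]cyclopentyl]but-2-yn-1-yl} O-phenyl carbonothioate (carbinol epimers) | CC/C=C\C[C@H](O[Si](CC)(CC)CC)/C=C/[C@H]1[C@H](O[Si](C)(C)C(C)(C)C)CC(=O)[C@@H]1C(OC(=S)Oc1ccccc1)C#CC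
F5 | step 9 | methyl hept-5-ynoate | CC#CCCCC(=O)OC
F6 | step 9 | methyl 7-[(1R,2R,3R)-3-[(tert-butyldimethylsilyl)oxy]-5-oxo-2-[(1E,3S,5Z)-3-[(triethylsilyl)oxy]octa-1,5-dien-1-yl]cyclopentyl]hept-5-ynoate | CC/C=C\C[C@H](O[Si](CC)(CC)CC)/C=C/[C@H]1[C@H](O[Si](C)(C)C(C)(C)C)CC(=O)[C@@H]1CC#CCCCC(=O)OC
F7 | step 9 | methyl (5Z)-7-[(1R,2R,3R)-3-[(tert-butyldimethylsilyl)oxy]-5-oxo-2-[(1E,3S,5Z)-3-[(triethylsilyl)oxy]octa-1,5-dien-1-yl]cyclopentyl]hept-5-enoate | CC/C=C\C[C@H](O[Si](CC)(CC)CC)/C=C/[C@H]1[C@H](O[Si](C)(C)C(C)(C)C)CC(=O)[C@@H]1C/C=C\CCCC(=O)OC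
F8 | step 9 | prostaglandin E3 methyl ester 11-(tert-butyldimethylsilyl) ether | CC/C=C\C[C@H](O)/C=C/[C@H]1[C@H](O[Si](C)(C)C(C)(C)C)CC(=O)[C@@H]1C/C=C\CCCC(=O)OC
F9 | step 9 | prostaglandin E3 11-(tert-butyldimethylsilyl) ether (free acid) | CC/C=C\C[C@H](O)/C=C/[C@H]1[C@H](O[Si](C)(C)C(C)(C)C)CC(=O)[C@@H]1C/C=C\CCCC(=O)O
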